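The ratio [free catalyst]/[partner] as charged, which I call the catalyst ratio, is 0.00806 in larch, 0.00500 in alder, 0.00310 in cedar, 0.00250 in elm and 0.0207 in oak.

| flask | substrate | partner | free catalyst | remark | time |
|---|---|---|---|---|---|
| summer | 0.034 M (in portions, 3) | 0.062 M | 0.31 mM | run made earlier; portions every 4.0 h |  |
| larch | 0.015 M (in portions, 3) | 0.0620 M | 0.50 mM | the portions of substrate follow each other after 4.0 h, the first at the start | 15 h |
| oak | 0.031 M (in portions, 3) | 0.0150 M | 0.31 mM | the portions of substrate follow each other after 2.5 h, the first at the start | 15 h |
| cedar | 0.031 M (in portions, 3) | 0.100 M | 0.31 mM | the portions of substrate follow each other after 4.0 h, the first at the start | 15 h |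
| elm | 0.020 M (in portions, 3) | 0.200 M | 0.50 mM | the portions of substrate follow each other after 4.0 h, the first at the start | 15 h |
| alder | 0.031 M (in portions, 3) | 0.0620 M | 0.31 mM | the portions of substrate follow each other after 4.0 h, the first at the start | 15 h |

- summer (time / h: target / %): 0.667: 0.3; 1.50: 0.7; 4.00: 1.2; 10.0: 5.1

(readings scatter by 0.5 percentage points)

* the flasks by amount of target, in percent of the substrate charged, highest first, at 15 h (larch / oak / cedar / elm / alder)
* the same order at 5.0 d (larch / oak / cedar / elm / alder)
* the amount of target, in percent of the substrate charged of the flask you put first, at 15 h
* the amount of target, in percent of the substrate charged of the flask you put last, at 15 h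

Which given numbers have to be known well? The scatter of 0.5 percentage points on the summer reading of 5.1% moves the top and low values, and a scale common to the flasks leaves their order as it is. The interval comes next: 3 portions have a mean age of 11.0 h at 15 h with the usual interval and 12.5 h in oak, a factor of 1.14. Partner has the widest span, a factor of 13.3 across these flasks, while catalyst spans 1.61, and the summer run varies neither.

That run reads target and nothing else, so the rest of its substrate is unseen. If partner also consumes substrate without catalyst, the catalysed share rises with the catalyst ratio, and extra partner lowers the target per substrate. My own reckoning therefore ranks the flasks with excess partner at 5.0 d as larch, alder, cedar, elm, following  the ratio. Oak has the highest ratio, but its partner is the limiting reagent, at 48.4% of its substrate, so I keep it apart.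

The forecast gives elm > larch > cedar > alder > oak at 15 h and elm > larch > cedar > alder > oak at 5.0 d, with 39% for its first flask and 2.6% for its last, on the ground “I guess first order in each”. Mine differs from it by putting elm last of the excess-partner flasks at 5.0 d.

The flasks give larch > elm > cedar > alder > oak at 15 h, with 24.5% and 3.53% at the two ends, and larch > alder > cedar > elm > oak at 5.0 d.

    partner + catalyst intermediate → free catalyst + target (k = 53.0 M⁻¹ h⁻¹)
    free catalyst + open intermediate ⇌ catalyst intermediate (K = 190 M⁻¹, k = 8590 M⁻¹ h⁻¹)
    substrate + free catalyst → free catalyst + open intermediate (k = 155 M⁻¹ h⁻¹)
    substrate + partner → uncatalysed product (k = 1.14 M⁻¹ h⁻¹)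

While substrate stood, it left by two steps side by side: with free catalyst into open intermediate and with partner into uncatalysed product. At larch's catalyst ratio, as charged, these two rates stand at 1.10 to one, a catalysed share of 52.4%, and larch holds 50.5% target at 120 h; its substrate stands at 0% at 150 h. Elm at 15.0 h already holds 70.1% uncatalysed product beside 22.3% target. The neighbour of oak charged with 0.060 M partner has a catalyst ratio of 0.00517, close to alder's 0.00500, and ends with 11.5% target and 12.3% open intermediate, against 10.6% and 11.5% in alder.

(The readings are simulated for substances that don't exist, noise included.)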